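The C9–C10 bond of ring B is the disconnection on which everything rests. C10 is the quaternary carbon that carries the C20 methyl, and C9 lies alpha to C8. A tertiary C10 radical, made by hydrogen-atom transfer to a C10=C20 methylidene on ring A, can therefore add to C9 of a C8-oxo C9=C11 enoate. One operation forms C9–C10, creates C20, closes ring B and sets C9 and C10, and it leaves the C8 ketone as the handle for the C8=C17 methylene. The precursor is a ring-A cyclohexane that already holds C5 and the C4 quaternary centre (methyl cis to the C5 chain, ester trans) and carries the 4-oxo-enoate chain on C5.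

Key step: step 9

Remark: labdane numbering is used throughout. Read from the SMILES, the target is 4R,5R,9S,10R,13S: the C4 ester carbon (C18) is equatorial and trans to C20, and the C4 methyl (C19) is axial. The precursor is therefore built with this centre in place instead of as a geminal diester, and all esters are methyl esters.

Step 1
Reactants: 1 5-chloropent-1-yne
Product: 3 2-(5-chloropent-1-en-2-yl)-4,4,5,5-tetramethyl-1,3,2-dioxaborolane, via alkenylalane 2 (not isolated)
Conditions: NiCl2(dppp) (3 mol%), DIBAL-H (1.3 equiv), THF, 0 → 22 °C; then MeOBpin, 0 → 80 °C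
Reagents that add atoms: 2-methoxy-4,4,5,5-tetramethyl-1,3,2-dioxaborolane, COB1OC(C)(C)C(C)(C)O1
Why: Nickel-catalysed alpha-selective hydroalumination of the terminal alkyne puts aluminium on the internal carbon, and aluminium-to-boron exchange with the methoxyboronate should give the 1,1-disubstituted alkenylboronate, the primary chloride being inert to DIBAL-H at this temperature.

Step 2
Reactants: 4 methyl 4,4-dimethoxybutanoate; 5 methyl (triphenylphosphoranylidene)acetate
Product: 7 methyl (2E)-6,6-dimethoxyhex-2-enoate, via 4,4-dimethoxybutanal 6 (not isolated)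
Conditions: DIBAL-H (1.05 equiv), CH2Cl2, −78 °C; then 5, −78 → 23 °C
Reagents that add atoms: none
Why: One-pot DIBAL-H half-reduction of the ester and Wittig olefination of the released aldehyde with the stabilised ylide, which by its nature should give the E-enoate while the acetal is inert to both reagents.

Step 3
Reactants: 7 methyl (2E)-6,6-dimethoxyhex-2-enoate; 3 2-(5-chloropent-1-en-2-yl)-4,4,5,5-tetramethyl-1,3,2-dioxaborolane
Product: 8 methyl (3S)-7-chloro-3-(3,3-dimethoxypropyl)-4-methylideneheptanoate
Conditions: [Rh(cod)OH]2 (2.5 mol%), (R)-BINAP (5.5 mol%), Et3N, 1,4-dioxane/H2O 10:1, 60 °C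
Reagents that add atoms: none
Why: Hayashi–Miyaura rhodium-catalysed asymmetric 1,4-addition of an alkenylboronate to an E-enoate, in which the (R)-BINAP complex should deliver the alkenyl group to the Si face of C3 (the sense in which it converts E-crotonates into (S)-3-substituted butanoates) and so set C5 as 3S.

Step 4
Reactants: 8 methyl (3S)-7-chloro-3-(3,3-dimethoxypropyl)-4-methylideneheptanoate
Product: 9 methyl (2RS,3S)-7-chloro-3-(3,3-dimethoxypropyl)-2-methyl-4-methylideneheptanoate
Conditions: LDA (1.1 equiv), THF, −78 °C; MeI, −78 °C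
Reagents that add atoms: iodomethane, CI
Why: Kinetic ester-enolate alkylation, in which methyl iodide at −78 °C should react far faster than the internal primary chloride; the configuration of the new C4–H centre does not matter because it is enolised again in step 5.

Step 5
Reactants: 9 methyl (2RS,3S)-7-chloro-3-(3,3-dimethoxypropyl)-2-methyl-4-methylideneheptanoate
Product: 10 methyl (1R,2R)-2-(3,3-dimethoxypropyl)-1-methyl-3-methylidenecyclohexane-1-carboxylate
Conditions: LDA (1.3 equiv), THF/DMPU, −78 → 23 °C
Reagents that add atoms: none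
Why: Intramolecular 6-exo-tet enolate cycloalkylation should close ring A through a chair transition state in which C5–H eclipses the enolate double bond (least allylic 1,3-strain), the C5 chain is equatorial and the tether attacks from the C10 side, so that C4 forms with its ester trans and its methyl cis to the C5 chain (1R,2R).

Step 6
Reactants: 10 methyl (1R,2R)-2-(3,3-dimethoxypropyl)-1-methyl-3-methylidenecyclohexane-1-carboxylate
Product: 11 methyl (1R,2R)-1-methyl-3-methylidene-2-(3-oxopropyl)cyclohexane-1-carboxylate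
Conditions: PPTS (0.2 equiv), acetone/H2O 9:1, 50 °C
Reagents that add atoms: water, O
Why: Acid-catalysed acetal hydrolysis under mild, buffered conditions that should leave the exocyclic alkene and the hindered ester untouched.

Step 7
Reactants: 11 methyl (1R,2R)-1-methyl-3-methylidene-2-(3-oxopropyl)cyclohexane-1-carboxylate; 12 methyl prop-2-ynoate
Product: 13 methyl (1R,2R)-2-[(3RS)-3-hydroxy-6-methoxy-6-oxohex-4-yn-1-yl]-1-methyl-3-methylidenecyclohexane-1-carboxylate
Conditions: 12, LiHMDS, THF, −78 °C; then 11, −78 °C; AcOH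
Reagents that add atoms: none
Why: Alkynylation of the aldehyde by the lithium acetylide of the propiolate at −78 °C, with the neopentylic C4 ester too hindered to compete; the carbinol configuration is removed in step 8.

Step 8
Reactants: 13 methyl (1R,2R)-2-[(3RS)-3-hydroxy-6-methoxy-6-oxohex-4-yn-1-yl]-1-methyl-3-methylidenecyclohexane-1-carboxylate
Product: 14 methyl (1R,2R)-2-[(4E)-6-methoxy-3,6-dioxohex-4-en-1-yl]-1-methyl-3-methylidenecyclohexane-1-carboxylate
Conditions: DABCO (0.2 equiv), DMSO, 23 °C
Reagents that add atoms: none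
Why: Amine-catalysed redox isomerisation of a gamma-hydroxy alkynoate (propargylic deprotonation to the allenol, then tautomerisation) should give the E 4-oxo-enoate without a separate oxidation.

Step 9
Reactants: 14 methyl (1R,2R)-2-[(4E)-6-methoxy-3,6-dioxohex-4-en-1-yl]-1-methyl-3-methylidenecyclohexane-1-carboxylate
Product: 15 methyl (1R,4aS,5R,8aR)-5-(2-methoxy-2-oxoethyl)-1,4a-dimethyl-6-oxodecahydronaphthalene-1-carboxylate
Conditions: Fe(acac)3 (0.5 equiv), PhSiH3 (2.5 equiv), EtOH/(CH2OH)2 5:1, 0.01 M, 60 °C
Reagents that add atoms: none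
Why: Fe(acac)3 and PhSiH3 form an iron hydride that transfers a hydrogen atom to C20 of the electron-rich 1,1-disubstituted alkene, giving the tertiary C10 radical and the C20 methyl; this nucleophilic radical adds to C9 of the ene-dicarbonyl, and the C11 radical alpha to the ester is reduced by divalent iron to the enolate and protonated by ethanol. The closest known reaction is the iron-hydride reductive olefin coupling (HAT-initiated Giese addition), established for inter- and intramolecular formation of quaternary carbons. Ring B closes in the 6-exo-trig mode (C10 onto C9), which is kinetically preferred over 7-endo attack at C11 although both alkene carbons are activated. C10 is controlled by the ring-A chair: with the C5 chain equatorial the new bond forms equatorially because axial attack on the beta face is blocked by the syn-axial C19 methyl on C4, which should give the trans fusion with C20 axial, as in the ring-B closures of C10 radicals in manganese-mediated polyene cyclisations. C9 is set by the chair-like transition state of the forming ring, which places the acetate arm equatorial, and because C9 lies alpha to the C8 ketone an axial epimer can equilibrate to the same 9-beta arrangement. The step needs hydrogen-atom transfer to select the isolated alkene over the electron-poor ene-dicarbonyl, which the polarity of the hydride donor secures, and high dilution keeps the closure intramolecular.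

Step 10
Reactants: 15 methyl (1R,4aS,5R,8aR)-5-(2-methoxy-2-oxoethyl)-1,4a-dimethyl-6-oxodecahydronaphthalene-1-carboxylate
Product: 16 methyl (1R,4aR,5S,8aR)-5-(2-methoxy-2-oxoethyl)-1,4a-dimethyl-6-methylidenedecahydronaphthalene-1-carboxylate
Conditions: Ph3PCH3Br, KHMDS, THF, 0 → 60 °C
Reagents that add atoms: methyltriphenylphosphonium bromide, C[P+](c1ccccc1)(c1ccccc1)c1ccccc1.[Br-]
Why: Wittig methylenation of the C8 ketone, to which the esters are inert, and any enolisation toward C9 can only return the thermodynamically preferred equatorial side chain.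

Step 11
Reactants: 16 methyl (1R,4aR,5S,8aR)-5-(2-methoxy-2-oxoethyl)-1,4a-dimethyl-6-methylidenedecahydronaphthalene-1-carboxylate
Product: 17 methyl (1R,4aR,5S,8aR)-5-(2-hydroxyethyl)-1,4a-dimethyl-6-methylidenedecahydronaphthalene-1-carboxylate
Conditions: DIBAL-H (2.3 equiv), CH2Cl2, −78 → −30 °C; Rochelle salt
Reagents that add atoms: none
Why: Sterically controlled DIBAL-H reduction should take the unhindered primary ester to the alcohol while the alpha-quaternary C4 ester, shielded by the axial C19 methyl, stays intact at low temperature and the alkene is not touched by the aluminium hydride.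

Step 12
Reactants: 17 methyl (1R,4aR,5S,8aR)-5-(2-hydroxyethyl)-1,4a-dimethyl-6-methylidenedecahydronaphthalene-1-carboxylate
Product: 18 methyl (1R,4aR,5S,8aR)-5-(2-bromoethyl)-1,4a-dimethyl-6-methylidenedecahydronaphthalene-1-carboxylate
Conditions: CBr4, PPh3, CH2Cl2, 0 °C
Reagents that add atoms: tetrabromomethane, BrC(Br)(Br)Br
Why: Appel bromination of the unhindered primary alcohol under neutral conditions.

Step 13
Reactants: 18 methyl (1R,4aR,5S,8aR)-5-(2-bromoethyl)-1,4a-dimethyl-6-methylidenedecahydronaphthalene-1-carboxylate; 19 (4S)-4-methyloxetan-2-one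
Product: 21 (3S)-5-[(1S,4aR,5R,8aR)-5-(methoxycarbonyl)-5,8a-dimethyl-2-methylidenedecahydronaphthalen-1-yl]-3-methylpentanoic acid, via Grignard reagent 20 (not isolated)
Conditions: Mg, LiCl, THF, 0 → 23 °C; then CuBr·SMe2 (10 mol%), 19, THF/Me2S, −30 → 0 °C; 1 M HCl
Reagents that add atoms: none
Why: Magnesium insertion gives the primary Grignard reagent, which the hindered C4 ester should tolerate at or below ambient temperature, and copper-catalysed SN2 opening of the beta-lactone at its methyl-bearing carbon (alkyl–oxygen cleavage) proceeds with inversion, so the (S)-lactone sets C13 as S and releases the C15 acid directly.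

Compound list

1 | 5-chloropent-1-yne | C#CCCCCl | starting material
2 | (5-chloropent-1-en-2-yl)bis(2-methylpropyl)alumane | C=C(CCCCl)[Al](CC(C)C)CC(C)C | intermediate (not isolated)
3 | 2-(5-chloropent-1-en-2-yl)-4,4,5,5-tetramethyl-1,3,2-dioxaborolane | C=C(CCCCl)B1OC(C)(C)C(C)(C)O1 | intermediate
4 | methyl 4,4-dimethoxybutanoate | COC(=O)CCC(OC)OC | starting material
5 | methyl (triphenylphosphoranylidene)acetate | COC(=O)C=P(c1ccccc1)(c1ccccc1)c1ccccc1 | starting material
6 | 4,4-dimethoxybutanal | COC(OC)CCC=O | intermediate (not isolated)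
7 | methyl (2E)-6,6-dimethoxyhex-2-enoate | COC(=O)/C=C/CCC(OC)OC | intermediate
8 | methyl (3S)-7-chloro-3-(3,3-dimethoxypropyl)-4-methylideneheptanoate | COC(=O)C[C@H](CCC(OC)OC)C(=C)CCCCl | intermediate
9 | methyl (2RS,3S)-7-chloro-3-(3,3-dimethoxypropyl)-2-methyl-4-methylideneheptanoate | COC(=O)C(C)[C@H](CCC(OC)OC)C(=C)CCCCl | intermediate
10 | methyl (1R,2R)-2-(3,3-dimethoxypropyl)-1-methyl-3-methylidenecyclohexane-1-carboxylate | C=C1CCC[C@@](C)(C(=O)OC)[C@@H]1CCC(OC)OC | intermediate
11 | methyl (1R,2R)-1-methyl-3-methylidene-2-(3-oxopropyl)cyclohexane-1-carboxylate | C=C1CCC[C@@](C)(C(=O)OC)[C@@H]1CCC=O | intermediate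
12 | methyl prop-2-ynoate | C#CC(=O)OC | starting material
13 | methyl (1R,2R)-2-[(3RS)-3-hydroxy-6-methoxy-6-oxohex-4-yn-1-yl]-1-methyl-3-methylidenecyclohexane-1-carboxylate | C=C1CCC[C@@](C)(C(=O)OC)[C@@H]1CCC(O)C#CC(=O)OC | intermediate
14 | methyl (1R,2R)-2-[(4E)-6-methoxy-3,6-dioxohex-4-en-1-yl]-1-methyl-3-methylidenecyclohexane-1-carboxylate | C=C1CCC[C@@](C)(C(=O)OC)[C@@H]1CCC(=O)/C=C/C(=O)OC | intermediate
15 | methyl (1R,4aS,5R,8aR)-5-(2-methoxy-2-oxoethyl)-1,4a-dimethyl-6-oxodecahydronaphthalene-1-carboxylate | O=C1CC[C@@H]2[C@](C)(CCC[C@@]2(C)C(=O)OC)[C@H]1CC(=O)OC | intermediate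
16 | methyl (1R,4aR,5S,8aR)-5-(2-methoxy-2-oxoethyl)-1,4a-dimethyl-6-methylidenedecahydronaphthalene-1-carboxylate | C=C1CC[C@@H]2[C@](C)(CCC[C@@]2(C)C(=O)OC)[C@H]1CC(=O)OC | intermediate
17 | methyl (1R,4aR,5S,8aR)-5-(2-hydroxyethyl)-1,4a-dimethyl-6-methylidenedecahydronaphthalene-1-carboxylate | C=C1CC[C@@H]2[C@](C)(CCC[C@@]2(C)C(=O)OC)[C@H]1CCO | intermediate
18 | methyl (1R,4aR,5S,8aR)-5-(2-bromoethyl)-1,4a-dimethyl-6-methylidenedecahydronaphthalene-1-carboxylate | C=C1CC[C@@H]2[C@](C)(CCC[C@@]2(C)C(=O)OC)[C@H]1CCBr | intermediate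
19 | (4S)-4-methyloxetan-2-one | C[C@H]1CC(=O)O1 | starting material
20 | bromo{2-[(1S,4aR,5R,8aR)-5-(methoxycarbonyl)-5,8a-dimethyl-2-methylidenedecahydronaphthalen-1-yl]ethyl}magnesium | C=C1CC[C@@H]2[C@](C)(CCC[C@@]2(C)C(=O)OC)[C@H]1CC[Mg]Br | intermediate (not isolated)
21 | (3S)-5-[(1S,4aR,5R,8aR)-5-(methoxycarbonyl)-5,8a-dimethyl-2-methylidenedecahydronaphthalen-1-yl]-3-methylpentanoic acid | C=C1CC[C@@H]2[C@](C)(CCC[C@@]2(C)C(=O)OC)[C@H]1CC[C@H](C)CC(=O)O | target

Total step count: 13. Longest linear sequence: 12 steps (4 → 21, steps 2 to 13); step 1 is a one-step side branch that joins at step 3.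

Steps most likely to fail

Step 9 (ring-B closure). The C10 radical may close through the ring-flipped conformer of ring A, in which the C5 chain is axial; this would erode the face selectivity at C10 and give cis-fused material. The iron hydride may also reduce the ene-dicarbonyl before cyclisation. The fallback sets out from 11 and returns at 15: the C9–C10 bond is made intermolecularly and ring B is closed by a Claisen condensation. Aldehyde 11 would be oxidised (NaClO2, NaH2PO4, 2-methylbut-2-ene, t-BuOH/H2O; Pinnick) to 3-[(1R,2R)-2-(methoxycarbonyl)-2-methyl-6-methylidenecyclohexyl]propanoic acid F1 and esterified (TMSCHN2, MeOH/PhMe) to methyl (1R,2R)-2-(3-methoxy-3-oxopropyl)-1-methyl-3-methylidenecyclohexane-1-carboxylate F2. Intermolecular Fe(acac)3/PhSiH3 coupling of F2 with dimethyl fumarate, whose approach to the C10 radical should be anti to the neighbouring C5 chain, would give dimethyl 2-[(1S,2R,3R)-3-(methoxycarbonyl)-2-(3-methoxy-3-oxopropyl)-1,3-dimethylcyclohexyl]butanedioate F3. NaOMe in MeOH should then effect Dieckmann closure of C7 onto the ester carbon attached to C9, the only six-membered mode that leaves an enolisable beta-keto ester, to give dimethyl (1R,4aS,5R,8aR)-5-(2-methoxy-2-oxoethyl)-1,4a-dimethyl-6-oxodecahydronaphthalene-1,7-dicarboxylate F4. NaCl in wet DMSO at 150 °C (Krapcho) removes the C7 ester and returns 15.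

Step 3 (conjugate alkenylation). Transmetalation of the hindered 1,1-disubstituted alkenylboronate may be slow, so that protodeboronation wins, or the face selectivity on the acyclic enoate may be incomplete. The fallback sets out from 6 (made from 4 as in step 2, here isolated) and 3 and returns at 8, and uses auxiliary-controlled cuprate addition. Aldehyde 6 would be olefinated (LiCl, i-Pr2NEt, MeCN; Masamune–Roush) with diethyl {2-oxo-2-[(4R)-2-oxo-4-phenyl-1,3-oxazolidin-3-yl]ethyl}phosphonate to (4R)-3-[(2E)-6,6-dimethoxyhex-2-enoyl]-4-phenyl-1,3-oxazolidin-2-one F5. Boronate 3 would be converted (CuBr2, MeOH/H2O, 80 °C) into 2-bromo-5-chloropent-1-ene F6, and bromine–lithium exchange (t-BuLi, Et2O, −78 °C) would give (5-chloropent-1-en-2-yl)lithium F7. After transmetalation (MgBr2·OEt2, CuBr·SMe2, THF/Me2S, −40 °C) the alkenyl group should add to the magnesium-chelated s-cis form of F5 from the face opposite the phenyl group, giving (4R)-3-[(3S)-7-chloro-3-(3,3-dimethoxypropyl)-4-methylideneheptanoyl]-4-phenyl-1,3-oxazolidin-2-one F8. NaOMe in MeOH at 0 °C cleaves the auxiliary and returns 8.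

Step 13 (side-chain attachment). The Grignard reagent may attack the C4 ester while it forms, or the lactone may open by acyl–oxygen instead of alkyl–oxygen cleavage. The fallback sets out from 18 and returns at 21, and replaces the magnesium reagent by an ester-tolerant zinc reagent and the chiral lactone by a catalyst-controlled hydrogenation. Bromide 18 would be converted (Zn dust, LiCl, THF, 50 °C) into bromo{2-[(1S,4aR,5R,8aR)-5-(methoxycarbonyl)-5,8a-dimethyl-2-methylidenedecahydronaphthalen-1-yl]ethyl}zinc F9. Negishi coupling (Pd(PPh3)4, THF) with methyl (2Z)-3-iodobut-2-enoate, with retention of alkene geometry, would give methyl (1R,4aR,5S,8aR)-5-[(3Z)-5-methoxy-3-methyl-5-oxopent-3-en-1-yl]-1,4a-dimethyl-6-methylidenedecahydronaphthalene-1-carboxylate F10. DIBAL-H at −78 °C should reduce only the unhindered conjugated ester, giving methyl (1R,4aR,5S,8aR)-5-[(3Z)-5-hydroxy-3-methylpent-3-en-1-yl]-1,4a-dimethyl-6-methylidenedecahydronaphthalene-1-carboxylate F11. Hydroxyl-directed hydrogenation (Ru(OAc)2[(S)-BINAP], H2, MeOH), in the sense known for nerol to (S)-citronellol, should give methyl (1R,4aR,5S,8aR)-5-[(3S)-5-hydroxy-3-methylpentyl]-1,4a-dimethyl-6-methylidenedecahydronaphthalene-1-carboxylate F12 without touching the isolated exocyclic alkene. Oxidation (TEMPO, PhI(OAc)2, MeCN/H2O) returns 21.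

Further compounds

F1 | step 9 | 3-[(1R,2R)-2-(methoxycarbonyl)-2-methyl-6-methylidenecyclohexyl]propanoic acid | C=C1CCC[C@@](C)(C(=O)OC)[C@@H]1CCC(=O)O
F2 | step 9 | methyl (1R,2R)-2-(3-methoxy-3-oxopropyl)-1-methyl-3-methylidenecyclohexane-1-carboxylate | C=C1CCC[C@@](C)(C(=O)OC)[C@@H]1CCC(=O)OC
F3 | step 9 | dimethyl 2-[(1S,2R,3R)-3-(methoxycarbonyl)-2-(3-methoxy-3-oxopropyl)-1,3-dimethylcyclohexyl]butanedioate | C[C@@]1(CCC[C@@](C)(C(=O)OC)[C@@H]1CCC(=O)OC)C(CC(=O)OC)C(=O)OC
F4 | step 9 | dimethyl (1R,4aS,5R,8aR)-5-(2-methoxy-2-oxoethyl)-1,4a-dimethyl-6-oxodecahydronaphthalene-1,7-dicarboxylate | O=C1C(C(=O)OC)C[C@@H]2[C@](C)(CCC[C@@]2(C)C(=O)OC)[C@H]1CC(=O)OC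
F5 | step 3 | (4R)-3-[(2E)-6,6-dimethoxyhex-2-enoyl]-4-phenyl-1,3-oxazolidin-2-one | O=C1OC[C@@H](c2ccccc2)N1C(=O)/C=C/CCC(OC)OC
F6 | step 3 | 2-bromo-5-chloropent-1-ene | C=C(Br)CCCCl
F7 | step 3 | (5-chloropent-1-en-2-yl)lithium | [Li]C(=C)CCCCl
F8 | step 3 | (4R)-3-[(3S)-7-chloro-3-(3,3-dimethoxypropyl)-4-methylideneheptanoyl]-4-phenyl-1,3-oxazolidin-2-one | O=C1OC[C@@H](c2ccccc2)N1C(=O)C[C@H](CCC(OC)OC)C(=C)CCCCl
F9 | step 13 | bromo{2-[(1S,4aR,5R,8aR)-5-(methoxycarbonyl)-5,8a-dimethyl-2-methylidenedecahydronaphthalen-1-yl]ethyl}zinc | C=C1CC[C@@H]2[C@](C)(CCC[C@@]2(C)C(=O)OC)[C@H]1CC[Zn]Br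
F10 | step 13 | methyl (1R,4aR,5S,8aR)-5-[(3Z)-5-methoxy-3-methyl-5-oxopent-3-en-1-yl]-1,4a-dimethyl-6-methylidenedecahydronaphthalene-1-carboxylate | C=C1CC[C@@H]2[C@](C)(CCC[C@@]2(C)C(=O)OC)[C@H]1CC/C(C)=C\C(=O)OC
F11 | step 13 | methyl (1R,4aR,5S,8aR)-5-[(3Z)-5-hydroxy-3-methylpent-3-en-1-yl]-1,4a-dimethyl-6-methylidenedecahydronaphthalene-1-carboxylate | C=C1CC[C@@H]2[C@](C)(CCC[C@@]2(C)C(=O)OC)[C@H]1CC/C(C)=C\CO
F12 | step 13 | methyl (1R,4aR,5S,8aR)-5-[(3S)-5-hydroxy-3-methylpentyl]-1,4a-dimethyl-6-methylidenedecahydronaphthalene-1-carboxylate | C=C1CC[C@@H]2[C@](C)(CCC[C@@]2(C)C(=O)OC)[C@H]1CC[C@H](C)CCO
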